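## Structural features

The target is a (2S)-flavanone: ring A (the benzo ring carrying the 7-hydroxyl) is fused to the dihydropyranone ring C, and C2 of ring C carries ring B. Ring B is the benzo ring of a 2,2-dimethylchroman (primed atoms). Its pyran ring D holds the gem-dimethyl carbon C2', the carbinol carbon C3' (S) and the benzylic methylene C4'; C8' bears a phenol next to the ring oxygen O1', and C6' is bonded to C2. The two stereocentres, C2 and C3', are five bonds apart across the flat ring B, so neither can steer the other and each needs its own source of absolute configuration. C2 is benzylic, alpha to O1 and beta to the C4 ketone, so base or strong acid opens ring C by a retro-oxa-Michael reaction and racemises it. The free phenols of rings A and B are electron-rich and easily oxidised, and the benzylic C2–O1 bond is a possible site of hydrogenolysis. The real difficulty is to place a single oxygen on C3' with S configuration, next to a quaternary carbon, without disturbing the labile C2 centre. The key step uses the fact that the C3'(OH)–C4'H2 unit is the reduced form of an oxirane across C3'–C4' of a 2,2-dimethyl-2H-chromene. That planar, electron-rich cis alkene in ring D is a favourable substrate for oxygen transfer from a Mn(salen) catalyst, and the benzylic C4'–O bond of the epoxide can afterwards be removed reductively.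

## Logic of the disconnections

17 to 16. The two phenolic O–H bonds are exchanged for O–benzyl bonds, and the C4'–H bond is exchanged for a C4'–O bond tied to the C3' oxygen as an oxirane. The reason is that all three benzylic C–O bonds of 16 yield to one reductive cleavage, so the free phenols and the finished carbinol appear together in the last operation. The gain is that no separate deprotection is needed and the oxidisable polyphenol is never carried through a step. The demand is that cleavage occurs only at the benzylic C4'–O bond (C3'–O kept, so C3' stays S), spares the C2–O1 bond and the ketone, and runs in a neutral medium so that C2 is not epimerised.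

16 to 15. The C3'–O and C4'–O bonds of the oxirane are cut. This removes C3' and the transient C4' as stereocentres and returns a flat cis alkene, the substrate class on which catalyst-controlled oxygen transfer is most dependable. The gain is that 15 has a single stereocentre and no sp3 oxygen on ring D. The forward step must select the alkene face by the reagent alone, prefer the alkene over the ketone, and avoid water and base so that ring C stays closed. The (3'S,4'S) pair describes the cis-fused oxirane, and since C4' ends as a methylene only C3' is carried into 17.

15 to 10 + 14. The C2–C6' bond, the only bond between the two halves, is cut. This gives an aryl nucleophile and a planar enone acceptor, and lets the forward C–C bond formation set C2. The gain is convergence: two achiral fragments of similar size and a shorter linear sequence. The demand is an enantioselective 1,4-addition of an electron-rich arylboron compound to a vinylogous ester, with the chromene alkene as a spectator and a product that is not opened under the conditions.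

10 to 7. The C6'–B bond is traced back to a C6'–Br bond. A bromide survives the construction of ring D and is converted to boron only when needed. The forward halogen–metal exchange must be faster than any attack on the alkene or the benzyl ether.

7 to 4. The C4'–C4a' and O1'–C2' bonds of ring D are cut. Ring D, its quaternary carbon and the alkene then arise together from an acyclic aryl ether by a thermal pericyclic cascade. The gain is a monocyclic arene. The demand is that the rearrangement goes to the one free ortho position and that the required heat is applied early, to a robust intermediate.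

4 to 2 + 3. The bond between the aryl oxygen and the tertiary propargylic carbon is cut, giving a phenol and a commercial five-carbon unit. The forward O-alkylation cannot be an SN2 reaction at a tertiary centre and needs copper-assisted ionisation.

2 to 1. The C–Br bond is cut back to a commercial monobenzyl catechol. The forward bromination must go para to the free hydroxyl.

14 to 12 to 11. In ring C the O1–C2 and C2–C3 bonds are cut, which removes the one carbon inserted between the acetyl methyl group and the phenol oxygen; then the benzyl O–C bond is cut. This leads to a commercial acetophenone. The forward benzylation must distinguish the free hydroxyl from the chelated one, which is kept for ring closure.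

## Other disconnections considered

Alternative 1: The cut is in ring D: the C4'–C4a' and O1'–C2' bonds are taken apart at the bromoarene stage, leading back to 4. Forward, heating 4 triggers a [3,3] shift to the free ortho carbon, rearomatisation, a 1,5-hydrogen shift and an oxa-6π ring closure. The product is 8-(benzyloxy)-6-bromo-2,2-dimethyl-2H-chromene A1, the same compound as 7.
- In favour: one C–C and one C–O bond, ring D and its quaternary carbon form in a single metal-free operation; the regiochemistry is fixed by the single open ortho position; the bromine handle is untouched.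
- Against: it creates no stereocentre, so a plan centred on it leaves both C2 and C3' to later steps and does not say how C3' receives its oxygen. The temperature also confines it to an early intermediate.
- Structure: it equals the epoxidation in count (two bonds, one ring) and is the better in kind, because one of its bonds is a C–C bond of the framework.
- Mechanism: it is the more predictable of the two, being substrate-controlled with no catalyst–substrate matching.
- Stereochemistry: the epoxidation is better (two centres against none).
- Step economy: no difference, because the chosen route already passes through A1 in step 3. The two are complementary; the epoxidation is the strategic step only because it solves the C3' problem.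

Alternative 2: Ring A is cut at C4a–C5 and C8–C8a. The flavanone is traced back to the monocyclic dienophile (2S)-2-[(3S)-8-(benzyloxy)-3-(tert-butyldimethylsilyloxy)-2,2-dimethylchroman-6-yl]-5-(phenylsulfinyl)-2,3-dihydro-4H-pyran-4-one A2 and the diene trans-1-methoxy-3-(trimethylsilyloxy)buta-1,3-diene A3. Forward, a [4+2] cycloaddition across the sulfinyl-bearing C4a=C8a bond is followed by syn-elimination of the sulfinyl group, loss of the methoxy group and tautomerisation to the phenol A4.
- In favour: the position of the ring-A oxygen follows from the polarity of A3, whose nucleophilic terminus bonds to C8a; two C–C bonds form; the ring-A phenol arrives unprotected. C2 of A2 could come from a catalytic asymmetric hetero-Diels–Alder construction of the dihydropyranone ring, a source of C2 of comparable standing to the conjugate addition used here.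
- Against: ring A is the one part of the target that is available ready-made, so building it spends steps where there is no difficulty. A vinylogous ester is a reluctant dienophile, and the sulfinyl group adds steps and a further stereogenic element. C2 in A2 and A4 must survive the thermal cycloaddition–elimination sequence. C3' must already be in place and silylated, so an asymmetric oxidation of a chromene is needed anyway, together with a protection–deprotection pair that the chosen plan avoids. Two different deprotections follow A4.
- Structure: its key step builds more carbon framework (two C–C bonds and a carbocycle against two C–O bonds and an oxirane) and is the better on that count, but it sets no stereocentre.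
- Mechanism: the cycloaddition is reliable in principle, but the aromatising cascade on a dihydropyranone has less support than Mn(salen) epoxidation has on chromenes.
- Step economy: it would be longer by an estimated four to six operations.

Alternative 3: Ring C is cut at C4a–C4, C4–C3 and O1–C2, going back to 5-(benzyloxy)-2-iodophenol A5, carbon monoxide A6 and (3S)-8-(benzyloxy)-3-(tert-butyldimethylsilyloxy)-6-ethynyl-2,2-dimethylchroman A7. Forward, a palladium-catalysed carbonylative coupling is followed in the same flask by 6-endo addition of the phenol oxygen to the new triple-bond acceptor, giving the flavone 7-(benzyloxy)-2-[(3S)-8-(benzyloxy)-3-(tert-butyldimethylsilyloxy)-2,2-dimethylchroman-6-yl]-4H-chromen-4-one A8. An enantioselective hydrogenation of C2=C3 to the flavanone A9, desilylation and hydrogenolysis would complete the route.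
- In favour: three components, three skeletal bonds and ring C in one step, which is more convergent and more bond-forming than the chosen key step. A8 is flat at C2, so no racemisation can occur before the last stages. No boronic acid is needed.
- Against: 5-exo closure to the five-membered benzofuranone isomer competes with 6-endo closure, and a toxic gas must be handled. C2 then depends on asymmetric reduction of a flavone double bond, which is less established than aryl conjugate addition to chromones and risks further reduction of the ketone. A7 requires C3' to be set and protected early and an alkyne to be installed.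
- Structure: it is the better in bonds formed and in convergence.
- Mechanism: it is weaker where it matters, because ring assembly and creation of C2 are two separate steps and the second is the uncertain one. In the chosen plan one step does both.
- Step economy: an estimated three or more steps longer.

Key step: step 8

Assumption: the senses of induction follow the accepted facial models, (S,S)-Mn(salen)Cl for the (3'S,4'S) oxirane of a 2,2-dimethyl-2H-chromene and (R)-t-BuPyOX for the 2S flavanone. If either proves opposite on the actual substrate, the mirror-image ligand is used and nothing else changes. The precursor 15 and the epoxide 16 were checked against the target and are kept unchanged: their descriptors are consistent with the 3'S alcohol, and the benzyl ethers are the best choice because they fall in the final hydrogenolysis.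

Step 1
Reactants: 1 2-(benzyloxy)phenol
Product: 2 2-(benzyloxy)-4-bromophenol
Conditions: NBS (1.0 equiv), MeCN, −10 °C to rt
Reagents that add atoms: N-bromosuccinimide, O=C1CCC(=O)N1Br
Why: Electrophilic aromatic bromination; the free hydroxyl is a stronger para director than the benzyloxy group, so bromine should enter C4, and one equivalent at low temperature limits ortho attack and dibromination.

Step 2
Reactants: 2 2-(benzyloxy)-4-bromophenol; 3 3-chloro-3-methylbut-1-yne
Product: 4 2-(benzyloxy)-4-bromo-1-[(2-methylbut-3-yn-2-yl)oxy]benzene
Conditions: 3 (1.3 equiv), DBU, CuCl2·2H2O (cat.), MeCN, 0 °C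
Reagents that add atoms: none
Why: Copper-catalysed propargylic etherification: the copper acetylide of 3 loses chloride to a copper allenylidene (a propargyl cation equivalent) that the phenoxide captures at the tertiary carbon, a substitution not open to the SN2 path; this is the standard mild entry to aryl 1,1-dimethylpropargyl ethers.

Step 3
Reactants: 4 2-(benzyloxy)-4-bromo-1-[(2-methylbut-3-yn-2-yl)oxy]benzene
Product: 7 8-(benzyloxy)-6-bromo-2,2-dimethyl-2H-chromene, via allenylphenol 5 (not isolated), via ortho-quinone methide 6 (not isolated)
Conditions: PhNEt2, 185 °C
Reagents that add atoms: none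
Why: Aromatic propargyl Claisen cascade: a [3,3] shift to C6, the only free ortho position, then tautomerisation to 5, a 1,5-hydrogen shift to 6 and oxa-6π electrocyclisation; the gem-dimethyl group favours each step, and the aryl bromide and benzyl ether are inert to heat alone.

Step 4
Reactants: 7 8-(benzyloxy)-6-bromo-2,2-dimethyl-2H-chromene
Product: 10 [8-(benzyloxy)-2,2-dimethyl-2H-chromen-6-yl]boronic acid, via aryllithium 8 (not isolated), via lithium triisopropoxyborate 9 (not isolated)
Conditions: n-BuLi, THF, −78 °C; B(Oi-Pr)3, −78 °C to rt; 1 M HCl, 0 °C
Reagents that add atoms: n-butyllithium, [Li]CCCC (lithium of 8 and 9 only); triisopropyl borate, CC(C)OB(OC(C)C)OC(C)C; water, O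
Why: Lithiation–borylation: bromine–lithium exchange at −78 °C is much faster than addition to the styrenyl alkene or metalation next to the benzyl ether, and the borate is hydrolysed by brief cold acid that the chromene tolerates.

Step 5
Reactants: 11 2,4-dihydroxyacetophenone
Product: 12 1-[4-(benzyloxy)-2-hydroxyphenyl]ethan-1-one
Conditions: BnBr (1.05 equiv), K2CO3, acetone, reflux
Reagents that add atoms: benzyl bromide, BrCc1ccccc1
Why: Williamson ether synthesis; the 2-hydroxyl is held in a hydrogen bond to the acetyl carbonyl and is the less reactive, so monoalkylation should occur at the 4-hydroxyl.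

Step 6
Reactants: 12 1-[4-(benzyloxy)-2-hydroxyphenyl]ethan-1-one
Product: 14 7-(benzyloxy)-4H-chromen-4-one, via enaminone 13 (not isolated)
Conditions: Me2NCH(OMe)2, 95 °C; then conc. HCl, CH2Cl2, 40 °C
Reagents that add atoms: N,N-dimethylformamide dimethyl acetal, COC(OC)N(C)C
Why: Enaminone chromone synthesis: condensation of the methyl ketone with the formamide acetal gives 13, and acid promotes addition of the chelated phenol to the enaminone and loss of dimethylamine, closing ring C.

Step 7
Reactants: 10 [8-(benzyloxy)-2,2-dimethyl-2H-chromen-6-yl]boronic acid; 14 7-(benzyloxy)-4H-chromen-4-one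
Product: 15 (2S)-7-(benzyloxy)-2-[8-(benzyloxy)-2,2-dimethyl-2H-chromen-6-yl]chroman-4-one
Conditions: 10 (1.5 equiv), Pd(OCOCF3)2 (5 mol%), (R)-t-BuPyOX (6 mol%), NH4PF6 (30 mol%), H2O (5 equiv), ClCH2CH2Cl, 60 °C
Reagents that add atoms: none
Why: Asymmetric conjugate addition of an arylboronic acid to a chromone under divalent-palladium catalysis with the pyridine–oxazoline ligand (R)-4-tert-butyl-2-(pyridin-2-yl)-4,5-dihydrooxazole: transmetalation gives a cationic aryl–palladium species, chromone C2=C3 inserts with the aryl group going to C2 in the enantio-determining step, and water protonates the palladium enolate, so no oxidant or base is present and ring C stays closed. C2 is set by the ligand, the (R) enantiomer being the one expected to give 2S. The chromene alkene should stay a spectator because it has no allylic hydrogen and its insertion product would have no syn beta-hydrogen.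

Step 8
Reactants: 15 (2S)-7-(benzyloxy)-2-[8-(benzyloxy)-2,2-dimethyl-2H-chromen-6-yl]chroman-4-one
Product: 16 (2S)-7-(benzyloxy)-2-[(3S,4S)-8-(benzyloxy)-3,4-epoxy-2,2-dimethylchroman-6-yl]chroman-4-one
Conditions: (S,S)-Mn(salen)Cl [salen = N,N'-bis(3,5-di-tert-butylsalicylidene)cyclohexane-1,2-diaminate] (5 mol%), NMO (5 equiv), m-CPBA (2 equiv), CH2Cl2, −78 °C; cold aq. Na2S2O3/NaHCO3
Reagents that add atoms: m-chloroperoxybenzoic acid, OOC(=O)c1cccc(Cl)c1
Why: m-CPBA in the presence of NMO oxidises the chloride of trivalent manganese to an oxo complex of pentavalent manganese, and NMO also fills the axial site, which keeps oxygen transfer fast at −78 °C and suppresses the uncatalysed peracid pathway. The cis C3'=C4' bond approaches the Mn=O unit side-on over the diamine bridge; the first C–O bond forms at C3' and leaves a benzylic radical at C4', which collapses on the same oxygen, so the oxirane is closed by a stepwise [2+1] oxygen-atom transfer (3-exo collapse) and, because ring D forbids rotation, is necessarily cis-fused. The closest known reaction type is the Jacobsen–Katsuki epoxidation of 2,2-dimethyl-2H-chromenes in its anhydrous low-temperature peracid variant. Both new centres, C3' and C4', are fixed by the catalyst: the (S,S) complex is expected to present the face that gives 3'S,4'S, and their cis relation follows from the ring. The C2 centre lies five bonds away on the far side of ring B and should neither match nor mismatch noticeably, so the step is under reagent control. Chemoselectivity is needed against the C4 ketone (Baeyer–Villiger oxidation), the benzylic C2–H bond and the benzyl ethers; it is secured by the high nucleophilicity of the alkene, which is conjugated with ring B and its ortho oxygen O1', set against a ketone deactivated by two donor oxygens. The absence of water and of any base stronger than the N-oxide keeps ring C closed, so C2 stays S; the acid-labile epoxide is freed from 3-chlorobenzoic acid by a short cold bicarbonate wash and passed through base-washed silica.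

Step 9
Reactants: 16 (2S)-7-(benzyloxy)-2-[(3S,4S)-8-(benzyloxy)-3,4-epoxy-2,2-dimethylchroman-6-yl]chroman-4-one
Product: 17 (2S)-2-[(3S)-3,8-dihydroxy-2,2-dimethylchroman-6-yl]-7-hydroxychroman-4-one
Conditions: H2 (1 atm), 10% Pd/C, EtOAc, rt
Reagents that add atoms: none
Why: Heterogeneous hydrogenolysis: the strained benzylic C4'–O bond of the aryl oxirane is cleaved at the benzylic carbon while the C3'–O bond is untouched, so C3' keeps its S configuration, and both aryl benzyl ethers fall in the same operation. A neutral aprotic medium at 1 atm, stopped when uptake ends, should spare the ketone and the C2–O1 bond and leave C2 unchanged.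

Compound list

1 | 2-(benzyloxy)phenol | Oc1ccccc1OCc1ccccc1 | starting material
2 | 2-(benzyloxy)-4-bromophenol | Oc1ccc(Br)cc1OCc1ccccc1 | intermediate
3 | 3-chloro-3-methylbut-1-yne | CC(C)(Cl)C#C | starting material
4 | 2-(benzyloxy)-4-bromo-1-[(2-methylbut-3-yn-2-yl)oxy]benzene | C#CC(C)(C)Oc1ccc(Br)cc1OCc1ccccc1 | intermediate
5 | 2-(benzyloxy)-4-bromo-6-(3-methylbuta-1,2-dien-1-yl)phenol | CC(C)=C=Cc1cc(Br)cc(OCc2ccccc2)c1O | intermediate (not isolated)
6 | 2-(benzyloxy)-4-bromo-6-(3-methylbut-2-en-1-ylidene)cyclohexa-2,4-dien-1-one | CC(C)=CC=C1C=C(Br)C=C(OCc2ccccc2)C1=O | intermediate (not isolated)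
7 | 8-(benzyloxy)-6-bromo-2,2-dimethyl-2H-chromene | CC1(C)C=Cc2cc(Br)cc(OCc3ccccc3)c2O1 | intermediate
8 | [8-(benzyloxy)-2,2-dimethyl-2H-chromen-6-yl]lithium | [Li]c1cc(OCc2ccccc2)c2OC(C)(C)C=Cc2c1 | intermediate (not isolated)
9 | lithium [8-(benzyloxy)-2,2-dimethyl-2H-chromen-6-yl]tri(propan-2-yloxy)borate | [Li+].CC(C)O[B-](OC(C)C)(OC(C)C)c1cc(OCc2ccccc2)c2OC(C)(C)C=Cc2c1 | intermediate (not isolated)
10 | [8-(benzyloxy)-2,2-dimethyl-2H-chromen-6-yl]boronic acid | OB(O)c1cc(OCc2ccccc2)c2OC(C)(C)C=Cc2c1 | intermediate
11 | 2,4-dihydroxyacetophenone | CC(=O)c1ccc(O)cc1O | starting material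
12 | 1-[4-(benzyloxy)-2-hydroxyphenyl]ethan-1-one | CC(=O)c1ccc(OCc2ccccc2)cc1O | intermediate
13 | (E)-1-[4-(benzyloxy)-2-hydroxyphenyl]-3-(dimethylamino)prop-2-en-1-one | CN(C)/C=C/C(=O)c1ccc(OCc2ccccc2)cc1O | intermediate (not isolated)
14 | 7-(benzyloxy)-4H-chromen-4-one | O=c1ccoc2cc(OCc3ccccc3)ccc12 | intermediate
15 | (2S)-7-(benzyloxy)-2-[8-(benzyloxy)-2,2-dimethyl-2H-chromen-6-yl]chroman-4-one | CC1(C)C=Cc2cc([C@@H]3CC(=O)c4ccc(OCc5ccccc5)cc4O3)cc(OCc6ccccc6)c2O1 | intermediate
16 | (2S)-7-(benzyloxy)-2-[(3S,4S)-8-(benzyloxy)-3,4-epoxy-2,2-dimethylchroman-6-yl]chroman-4-one | CC1(C)Oc2c(OCc3ccccc3)cc([C@@H]4CC(=O)c5ccc(OCc6ccccc6)cc5O4)cc2[C@@H]7O[C@@H]71 | intermediate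
17 | (2S)-2-[(3S)-3,8-dihydroxy-2,2-dimethylchroman-6-yl]-7-hydroxychroman-4-one | CC1(C)Oc2c(O)cc([C@@H]3CC(=O)c4ccc(O)cc4O3)cc2C[C@@H]1O | target

Total step count: 9. Longest linear sequence: 7 steps (1 to 2 to 4 to 7 to 10 to 15 to 16 to 17, steps 1, 2, 3, 4, 7, 8, 9). The chromone branch (steps 5 and 6) joins at step 7.

Steps least certain to work

Step 8 (key step). The most likely failures are incomplete face selection, or acid-induced opening or hydride-shift isomerisation of the electron-rich benzylic epoxide by 3-chlorobenzoic acid during reaction or work-up; partial epimerisation at C2 is a lesser risk. The fallback installs C3' before the flavanone exists and sets out from 7.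
- Epoxidation of 7 with (S,S)-Mn(salen)Cl, aqueous NaOCl and 4-phenylpyridine N-oxide in CH2Cl2 at 0 °C should give (3S,4S)-8-(benzyloxy)-6-bromo-3,4-epoxy-2,2-dimethylchroman F1. No base-sensitive group is present at this stage.
- LiAlH4 in THF at 0 °C should deliver hydride to the benzylic C4, the only position open to SN2 attack, giving (3S)-8-(benzyloxy)-6-bromo-2,2-dimethylchroman-3-ol F2.
- NaH and BnBr in DMF give (3S)-3,8-bis(benzyloxy)-6-bromo-2,2-dimethylchroman F3.
- Lithiation–borylation as in step 4 gives [(3S)-3,8-bis(benzyloxy)-2,2-dimethylchroman-6-yl]boronic acid F4.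
- Conjugate addition to 14 under the conditions of step 7 gives (2S)-7-(benzyloxy)-2-[(3S)-3,8-bis(benzyloxy)-2,2-dimethylchroman-6-yl]chroman-4-one F5.
- Hydrogenolysis of the three benzyl ethers (H2, Pd(OH)2/C, EtOAc) returns to the route at 17.

This costs two more steps, removes the late oxidation, and takes the alkene out of the boronic acid.

Step 7. The most likely failure is loss of the electron-rich boronic acid by protodeboronation faster than insertion into the comparatively unreactive vinylogous ester; insufficient enantioselectivity is the second risk. The fallback forms ring C by closing the O1–C2 bond and secures C2 by kinetic resolution. It sets out from 7 and 12.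
- The aryllithium 8, made from 7 as in step 4, is quenched with DMF to give 8-(benzyloxy)-2,2-dimethyl-2H-chromene-6-carbaldehyde F6.
- Claisen–Schmidt condensation with 12 (KOH, EtOH, rt) gives (E)-1-[4-(benzyloxy)-2-hydroxyphenyl]-3-[8-(benzyloxy)-2,2-dimethyl-2H-chromen-6-yl]prop-2-en-1-one F7.
- NaOAc in refluxing EtOH closes it by oxa-Michael addition to racemic 7-(benzyloxy)-2-[8-(benzyloxy)-2,2-dimethyl-2H-chromen-6-yl]chroman-4-one F8.
- Asymmetric transfer hydrogenation with RuCl(p-cymene)[(R,R)-TsDPEN] or its (S,S) enantiomer in HCO2H–Et3N, the enantiomer being chosen on F8 so that the 2R ketone reacts faster, converts that half into (2R,4R)-7-(benzyloxy)-2-[8-(benzyloxy)-2,2-dimethyl-2H-chromen-6-yl]chroman-4-ol F9. The unreacted 2S ketone is separated and the route is rejoined at 15.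

At most half of the material is kept.

Step 9. The most likely failures are over-reduction (hydrogenolysis of the benzylic C2–O1 bond or reduction of the ketone), or isomerisation of the epoxide to a 3-chromanone on an acidic catalyst surface before hydrogen is delivered, which would erode C3'. The fallback separates the two events and avoids hydrogen over palladium. It sets out from 16.
- Cp2TiCl, made from Cp2TiCl2 and Zn dust in THF, with 1,4-cyclohexadiene should open the oxirane homolytically through trivalent titanium to the benzylic C4' radical, which takes up a hydrogen atom. This gives (2S)-7-(benzyloxy)-2-[(3S)-8-(benzyloxy)-3-hydroxy-2,2-dimethylchroman-6-yl]chroman-4-one F10.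
- BCl3 with pentamethylbenzene in CH2Cl2 at −78 °C then cleaves both aryl benzyl ethers without a reductant and returns to the route at 17.

Step 2. The most likely failure is slow O-alkylation of the ortho-substituted, bromine-deactivated phenoxide by the tertiary chloride, with loss of 3 by elimination. The fallback sets out from 2 and uses a carbonyl condensation in place of the ether and its rearrangement. Heating 2 with 3-methylbut-2-enal and PhB(OH)2 (propionic acid cat., toluene, reflux, water removed) should give 8-(benzyloxy)-6-bromo-4-(2-methylprop-1-en-1-yl)-2-phenyl-4H-1,3,2-benzodioxaborinine F11. This fragments thermally to the ortho-quinone methide 6, which closes by oxa-6π electrocyclisation; the route is rejoined at 7, with steps 2 and 3 replaced by one operation.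

Further compounds

F1 | step 8 | (3S,4S)-8-(benzyloxy)-6-bromo-3,4-epoxy-2,2-dimethylchroman | CC1(C)Oc2c(OCc3ccccc3)cc(Br)cc2[C@@H]7O[C@@H]71
F2 | step 8 | (3S)-8-(benzyloxy)-6-bromo-2,2-dimethylchroman-3-ol | CC1(C)Oc2c(OCc3ccccc3)cc(Br)cc2C[C@@H]1O
F3 | step 8 | (3S)-3,8-bis(benzyloxy)-6-bromo-2,2-dimethylchroman | CC1(C)Oc2c(OCc3ccccc3)cc(Br)cc2C[C@@H]1OCc4ccccc4
F4 | step 8 | [(3S)-3,8-bis(benzyloxy)-2,2-dimethylchroman-6-yl]boronic acid | CC1(C)Oc2c(OCc3ccccc3)cc(B(O)O)cc2C[C@@H]1OCc4ccccc4
F5 | step 8 | (2S)-7-(benzyloxy)-2-[(3S)-3,8-bis(benzyloxy)-2,2-dimethylchroman-6-yl]chroman-4-one | CC1(C)Oc2c(OCc3ccccc3)cc([C@@H]4CC(=O)c5ccc(OCc6ccccc6)cc5O4)cc2C[C@@H]1OCc7ccccc7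
F6 | step 7 | 8-(benzyloxy)-2,2-dimethyl-2H-chromene-6-carbaldehyde | CC1(C)C=Cc2cc(C=O)cc(OCc3ccccc3)c2O1
F7 | step 7 | (E)-1-[4-(benzyloxy)-2-hydroxyphenyl]-3-[8-(benzyloxy)-2,2-dimethyl-2H-chromen-6-yl]prop-2-en-1-one | CC1(C)C=Cc2cc(/C=C/C(=O)c3ccc(OCc4ccccc4)cc3O)cc(OCc5ccccc5)c2O1
F8 | step 7 | racemic 7-(benzyloxy)-2-[8-(benzyloxy)-2,2-dimethyl-2H-chromen-6-yl]chroman-4-one | CC1(C)C=Cc2cc(C3CC(=O)c4ccc(OCc5ccccc5)cc4O3)cc(OCc6ccccc6)c2O1
F9 | step 7 | (2R,4R)-7-(benzyloxy)-2-[8-(benzyloxy)-2,2-dimethyl-2H-chromen-6-yl]chroman-4-ol | CC1(C)C=Cc2cc([C@H]3C[C@@H](O)c4ccc(OCc5ccccc5)cc4O3)cc(OCc6ccccc6)c2O1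
F10 | step 9 | (2S)-7-(benzyloxy)-2-[(3S)-8-(benzyloxy)-3-hydroxy-2,2-dimethylchroman-6-yl]chroman-4-one | CC1(C)Oc2c(OCc3ccccc3)cc([C@@H]4CC(=O)c5ccc(OCc6ccccc6)cc5O4)cc2C[C@@H]1O
F11 | step 2 | 8-(benzyloxy)-6-bromo-4-(2-methylprop-1-en-1-yl)-2-phenyl-4H-1,3,2-benzodioxaborinine | CC(C)=CC1OB(c2ccccc2)Oc2c(OCc3ccccc3)cc(Br)cc12
A1 | alternative 1 | 8-(benzyloxy)-6-bromo-2,2-dimethyl-2H-chromene | CC1(C)C=Cc2cc(Br)cc(OCc3ccccc3)c2O1
A2 | alternative 2 | (2S)-2-[(3S)-8-(benzyloxy)-3-(tert-butyldimethylsilyloxy)-2,2-dimethylchroman-6-yl]-5-(phenylsulfinyl)-2,3-dihydro-4H-pyran-4-one (sulfur configuration not specified) | CC1(C)Oc2c(OCc3ccccc3)cc([C@@H]4CC(=O)C(S(=O)c5ccccc5)=CO4)cc2C[C@@H]1O[Si](C)(C)C(C)(C)C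
A3 | alternative 2 | trans-1-methoxy-3-(trimethylsilyloxy)buta-1,3-diene | CO/C=C/C(=C)O[Si](C)(C)C
A4 | alternative 2 | (2S)-2-[(3S)-8-(benzyloxy)-3-(tert-butyldimethylsilyloxy)-2,2-dimethylchroman-6-yl]-7-hydroxychroman-4-one | CC1(C)Oc2c(OCc3ccccc3)cc([C@@H]4CC(=O)c5ccc(O)cc5O4)cc2C[C@@H]1O[Si](C)(C)C(C)(C)C
A5 | alternative 3 | 5-(benzyloxy)-2-iodophenol | Oc1cc(OCc2ccccc2)ccc1I
A6 | alternative 3 | carbon monoxide | [C-]#[O+]
A7 | alternative 3 | (3S)-8-(benzyloxy)-3-(tert-butyldimethylsilyloxy)-6-ethynyl-2,2-dimethylchroman | CC1(C)Oc2c(OCc3ccccc3)cc(C#C)cc2C[C@@H]1O[Si](C)(C)C(C)(C)C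
A8 | alternative 3 | 7-(benzyloxy)-2-[(3S)-8-(benzyloxy)-3-(tert-butyldimethylsilyloxy)-2,2-dimethylchroman-6-yl]-4H-chromen-4-one | CC1(C)Oc2c(OCc3ccccc3)cc(-c4cc(=O)c5ccc(OCc6ccccc6)cc5o4)cc2C[C@@H]1O[Si](C)(C)C(C)(C)C
A9 | alternative 3 | (2S)-7-(benzyloxy)-2-[(3S)-8-(benzyloxy)-3-(tert-butyldimethylsilyloxy)-2,2-dimethylchroman-6-yl]chroman-4-one | CC1(C)Oc2c(OCc3ccccc3)cc([C@@H]4CC(=O)c5ccc(OCc6ccccc6)cc5O4)cc2C[C@@H]1O[Si](C)(C)C(C)(C)C
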